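**Retrosynthetic overview**
1. Target 42 ⇐ diol 41 (double acetylation) ⇐ macrocyclic core 34, onto which the C9 (S)-2-methylglycidate (acid 37) and the C14 senecioate are placed late.
2. Ten-membered ring (last carbocycle formed): C9–C10 bond by Nozaki–Hiyama–Kishi closure of iodo-aldehyde 33.
3. Butenolide: C7=C11 by intramolecular Horner–Wadsworth–Emmons reaction of α-acyloxy ketone 30; acid 26 supplies C11–C13.
4. Key union: intermolecular (S)-proline aldol forming C6–C7 between bis-epoxy aldehyde 16 (fragment A: C1–C6, C10, C14, C15) and dioxanone 17 (fragment B: C7–C9).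
5. Fragment A from 1 + 5 (Stille), two Sharpless epoxidations and an iodo-Wittig. Ring order: C2–C3 oxirane → C4–C5 oxirane → temporary dioxane → butenolide → ten-membered ring → side-chain oxirane (arrives with 37).

Assumption: locants are those of the germacranolide skeleton (C1–C10 ring, C11–C13 lactone carbons, C14 on C10, C15 on C4); the target read from the SMILES is 1(10)Z,2R,3S,4S,5S,6R,8R,9R with an (S)-2-methyloxirane-2-carboxylate on O9. TBS = tert-butyldimethylsilyl, TES = triethylsilyl, TBDPS = tert-butyldiphenylsilyl, PMB = 4-methoxybenzyl.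

**Fragment A**

Step 1
Reactants: 1 but-2-yn-1-ol
Product: 3 (Z)-3-iodobut-2-en-1-ol, via cyclic alkenylalanate 2 (not isolated)
Conditions: NaAlH2(OCH2CH2OMe)2, THF, 0 °C to rt; then I2, THF, −78 to 0 °C
Reagents that add atoms: iodine, [I][I]
Why: Hydroxyl-directed trans-hydroalumination puts aluminium on C3 inside a five-membered alanate, and iodinolysis of the C–Al bond with retention gives only the Z vinyl iodide (hydroalumination–iodination).

Step 2
Reactants: 3 (Z)-3-iodobut-2-en-1-ol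
Product: 4 TBS ether of 3
Conditions: t-BuMe2SiCl, imidazole, CH2Cl2, 0 °C
Reagents that add atoms: tert-butyldimethylsilyl chloride, CC(C)(C)[Si](C)(C)Cl
Why: Routine silyl ether formation masks the future C6 hydroxyl until the second epoxidation.

Step 3
Reactants: 4 TBS ether of 3; 5 (E)-3-(tributylstannyl)prop-2-en-1-ol
Product: 6 (2E,4Z)-dienol
Conditions: PdCl2(MeCN)2 (5 mol%), DMF, 25 °C
Reagents that add atoms: none
Why: Stille cross-coupling (oxidative addition to zerovalent palladium, transmetallation, reductive elimination) retains both alkene geometries and gives the 2E,4Z diene.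

Step 4
Reactants: 6 (2E,4Z)-dienol
Product: 7 (2R,3R)-epoxy alcohol
Conditions: Ti(OiPr)4 (10 mol%), D-(−)-diethyl tartrate (12 mol%), t-BuOOH, 4 Å MS, CH2Cl2, −20 °C
Reagents that add atoms: tert-butyl hydroperoxide, CC(C)(C)OO
Why: Sharpless asymmetric epoxidation touches only the allylic-alcohol alkene, and the D-(−)-tartrate catalyst delivers oxygen to the face that gives the (2R,3R) trans-epoxide (C2, C3 of the target).

Step 5
Reactants: 7 (2R,3R)-epoxy alcohol
Product: 8 epoxy aldehyde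
Conditions: Dess–Martin periodinane, pyridine, CH2Cl2, 0 °C
Reagents that add atoms: none
Why: Buffered Dess–Martin oxidation gives the trans-epoxy aldehyde without epimerisation or opening of the vinyl epoxide.

Step 6
Reactants: 9 ethyl (triphenylphosphoranylidene)acetate
Product: 10 α-iodo ylide
Conditions: I2, K2CO3, MeOH, 0 °C
Reagents that add atoms: iodine, [I][I]
Why: Electrophilic iodination of the stabilised ylide followed by deprotonation of the iodophosphonium salt gives the α-iodo ylide.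

Step 7
Reactants: 8 epoxy aldehyde; 10 α-iodo ylide
Product: 11 (Z)-α-iodo enoate
Conditions: CH2Cl2, 25 °C
Reagents that add atoms: none
Why: Wittig olefination with the stabilised α-iodo ylide places the ester trans to the epoxide carbon, i.e. the (Z)-2-iodo enoate with iodine cis to C2; no stereocentre is formed.

Step 8
Reactants: 11 (Z)-α-iodo enoate
Product: 12 (Z)-2-iodo allylic alcohol
Conditions: i-Bu2AlH (2.2 equiv), CH2Cl2, −78 °C
Reagents that add atoms: none
Why: Low-temperature ester reduction to the allylic alcohol is faster than hydride attack on the epoxide or the vinyl iodide.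

Step 9
Reactants: 12 (Z)-2-iodo allylic alcohol
Product: 13 C14 PMB ether
Conditions: NaH, 4-MeOC6H4CH2Cl, Bu4NI (cat.), THF/DMF, 0 °C
Reagents that add atoms: 4-methoxybenzyl chloride, COc1ccc(CCl)cc1
Why: Williamson etherification gives an ether that, unlike an allylic ester, is not expelled from the later vinylchromium and can be removed oxidatively at the end.

Step 10
Reactants: 13 C14 PMB ether
Product: 14 C6 allylic alcohol
Conditions: Bu4NF, AcOH, THF, 0 °C
Reagents that add atoms: none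
Why: Buffered fluoride desilylation frees the primary allylic alcohol that directs the second epoxidation.

Step 11
Reactants: 14 C6 allylic alcohol
Product: 15 bis-epoxy alcohol
Conditions: Ti(OiPr)4 (10 mol%), L-(+)-diethyl tartrate (12 mol%), t-BuOOH, 4 Å MS, CH2Cl2, −20 °C
Reagents that add atoms: tert-butyl hydroperoxide, CC(C)(C)OO
Why: Sharpless asymmetric epoxidation of the nerol-type (Z)-allylic alcohol sets the (4S,5S) cis-epoxide under L-(+)-tartrate control, run cold and catalytic in titanium so that epoxidation outpaces opening of the neighbouring vinyl epoxide.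

Step 12
Reactants: 15 bis-epoxy alcohol
Product: 16 bis-epoxy aldehyde (fragment A)
Conditions: Dess–Martin periodinane, pyridine, CH2Cl2, 0 °C
Reagents that add atoms: none
Why: Dess–Martin oxidation gives the configurationally stable cis-epoxy aldehyde.

**Key union and C6–C9 elaboration**

Step 13
Reactants: 16 bis-epoxy aldehyde (fragment A); 17 2,2-dimethyl-1,3-dioxan-5-one (fragment B)
Product: 18 (6S,7S)-anti aldol adduct
Conditions: (S)-proline (30 mol%), 17 (3 equiv), DMF, 4 °C, 4 d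
Reagents that add atoms: none
Why: Proline enamine aldol (List–Houk transition state) in which the E-enamine of the dioxanone adds to one aldehyde face to give the anti adduct with the C6 configuration of the target, the catalyst overriding the weak Felkin bias of the epoxy aldehyde (C7 is a temporary stereocentre).

Step 14
Reactants: 18 anti aldol adduct
Product: 19 C6 TES ether
Conditions: Et3SiOTf, 2,6-lutidine, CH2Cl2, −78 °C
Reagents that add atoms: triethylsilyl trifluoromethanesulfonate, CC[Si](CC)(CC)OS(=O)(=O)C(F)(F)F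
Why: Silylation of the aldol hydroxyl stops retro-aldol cleavage and differentiates O6 from the hydroxyl formed next.

Step 15
Reactants: 19 C6 TES ether
Product: 20 C8 alcohol
Conditions: LiBH(s-Bu)3, THF, −78 °C
Reagents that add atoms: none
Why: Ring-controlled ketone reduction in which the bulky hydride attacks the chair dioxanone equatorially and gives the axial C8 alcohol cis to the C7 side chain, i.e. the 6,8-anti relationship of the target.

Step 16
Reactants: 20 C8 alcohol
Product: 21 C8 TBS ether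
Conditions: t-BuMe2SiOTf, 2,6-lutidine, CH2Cl2, −78 to 0 °C
Reagents that add atoms: tert-butyldimethylsilyl trifluoromethanesulfonate, CC(C)(C)[Si](C)(C)OS(=O)(=O)C(F)(F)F
Why: The silyl triflate silylates the hindered axial alcohol, and O8 stays protected until the final steps.

Step 17
Reactants: 21 C8 TBS ether
Product: 22 C6 alcohol
Conditions: HF·pyridine, pyridine, THF, 0 °C
Reagents that add atoms: none
Why: Buffered HF cleaves the secondary TES ether much faster than the TBS ether or the acetonide (selective desilylation).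

Step 18
Reactants: 23 benzyl 2-(diethoxyphosphoryl)acetate
Product: 24 hydroxymethyl phosphonate
Conditions: (CH2O)n (1.1 equiv), piperidine (0.1 equiv), THF, 60 °C
Reagents that add atoms: formaldehyde (as paraformaldehyde), C=O
Why: Amine-catalysed aldol-type hydroxymethylation of the doubly activated methylene; with only catalytic base the adduct does not go on to olefination.

Step 19
Reactants: 24 hydroxymethyl phosphonate
Product: 25 TBDPS ether
Conditions: t-BuPh2SiCl, imidazole, DMF, 25 °C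
Reagents that add atoms: tert-butyldiphenylsilyl chloride, CC(C)(C)[Si](Cl)(c1ccccc1)c1ccccc1
Why: Silylation of the primary alcohol gives the acid-stable silyl ether that becomes O13.

Step 20
Reactants: 25 TBDPS ether
Product: 26 phosphono acid
Conditions: H2 (1 atm), Pd/C, EtOAc, 25 °C
Reagents that add atoms: none
Why: Hydrogenolysis frees the carboxylic acid under neutral conditions, avoiding base-induced β-elimination.

Step 21
Reactants: 22 C6 alcohol; 26 phosphono acid
Product: 27 C6 phosphonoacetate ester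
Conditions: DCC, DMAP (cat.), CH2Cl2, 0 to 25 °C
Reagents that add atoms: none
Why: Steglich esterification attaches the C11–C13 unit to O6 with retention at C6 (the C11 epimer mixture is of no consequence).

Step 22
Reactants: 27 C6 phosphonoacetate ester
Product: 28 7,9-diol
Conditions: PPTS (0.2 equiv), MeOH, 25 °C
Reagents that add atoms: none
Why: Acid-catalysed transketalisation removes the 1,3-dioxane under the mildest protic conditions, which the epoxides, the TBS, TBDPS and PMB ethers should survive.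

Step 23
Reactants: 28 7,9-diol
Product: 29 C9 TES ether
Conditions: Et3SiCl, imidazole, CH2Cl2, −20 °C
Reagents that add atoms: triethylsilyl chloride, CC[Si](Cl)(CC)CC
Why: The primary C9 hydroxyl is silylated selectively over the hindered secondary C7 hydroxyl (steric differentiation).

Step 24
Reactants: 29 C9 TES ether
Product: 30 C7 ketone
Conditions: Dess–Martin periodinane, pyridine, CH2Cl2, 0 °C
Reagents that add atoms: none
Why: Dess–Martin oxidation turns the temporary C7 carbinol into the ketone needed for lactone annulation.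

Step 25
Reactants: 30 C7 ketone
Product: 31 butenolide
Conditions: LiCl, i-Pr2NEt, MeCN, 0 to 25 °C
Reagents that add atoms: none
Why: Intramolecular Horner–Wadsworth–Emmons reaction under Masamune–Roush conditions, where the phosphonate is far more acidic than the ketone α-positions so that five-ring closure to the tetrasubstituted butenolide precedes epimerisation or β-elimination.

Step 26
Reactants: 31 butenolide
Product: 32 C9 alcohol
Conditions: HF·pyridine, pyridine, THF, 0 °C
Reagents that add atoms: none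
Why: Buffered HF removes the primary TES ether selectively in the presence of the TBS and TBDPS ethers.

Step 27
Reactants: 32 C9 alcohol
Product: 33 iodo-aldehyde
Conditions: Dess–Martin periodinane, pyridine, CH2Cl2, 0 °C
Reagents that add atoms: none
Why: Dess–Martin oxidation gives the α-silyloxy aldehyde, which is used at once to avoid epimerisation at C8.

**Ring closure and endgame**

Step 28
Reactants: 33 iodo-aldehyde
Product: 34 macrocyclic C9 alcohol
Conditions: CrCl2 (10 equiv), NiCl2 (0.1 equiv), DMSO/THF, 25 °C, 0.002 M, slow addition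
Reagents that add atoms: none
Why: Nozaki–Hiyama–Kishi reaction in which zerovalent nickel inserts into the vinyl iodide with retention, transmetallation to trivalent chromium gives a vinylchromium that adds only to the aldehyde, and the Z alkene holds C2 and C9 cis for ring closure; the C9 carbinol is set by substrate control in the ring-closing transition state and is planned as the 8,9-syn (9R) epimer.

Step 29
Reactants: 35 2-methylprop-2-en-1-ol
Product: 36 (R)-2-methylglycidol
Conditions: Ti(OiPr)4 (10 mol%), D-(−)-diethyl tartrate (12 mol%), t-BuOOH, 4 Å MS, CH2Cl2, −20 °C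
Reagents that add atoms: tert-butyl hydroperoxide, CC(C)(C)OO
Why: Sharpless asymmetric epoxidation, in which the D-(−)-tartrate catalyst gives the (R)-epoxy alcohol.

Step 30
Reactants: 36 (R)-2-methylglycidol
Product: 37 (S)-2-methyloxirane-2-carboxylic acid
Conditions: RuCl3 (2 mol%), NaIO4, MeCN/EtOAc/H2O, 0 to 25 °C
Reagents that add atoms: sodium periodate, [Na+].[O-]I(=O)(=O)=O
Why: Ruthenium tetroxide generated in situ oxidises the primary alcohol to the acid without touching the oxirane, and the stereocentre is unchanged (the descriptor becomes S by priority only).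

Step 31
Reactants: 34 macrocyclic C9 alcohol; 37 (S)-2-methyloxirane-2-carboxylic acid
Product: 38 C9 glycidate
Conditions: DCC, DMAP, CH2Cl2, 0 to 25 °C
Reagents that add atoms: none
Why: Steglich esterification of the allylic C9 alcohol with retention brings in the third oxirane with its stereocentre already fixed.

Step 32
Reactants: 38 C9 glycidate
Product: 39 C14 alcohol
Conditions: DDQ, CH2Cl2/pH 7 buffer, 0 °C
Reagents that add atoms: none
Why: Oxidative PMB cleavage (hydride abstraction, then hydrolysis of the oxocarbenium ion) is orthogonal to the silyl ethers, esters and epoxides.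

Step 33
Reactants: 39 C14 alcohol
Product: 40 C14 senecioate
Conditions: 3-methylbut-2-enoyl chloride, pyridine, CH2Cl2, 0 °C
Reagents that add atoms: 3-methylbut-2-enoyl chloride, CC(C)=CC(Cl)=O
Why: Acylation of the primary allylic alcohol with pyridine as the only base avoids ketene formation and deconjugation of the senecioyl group.

Step 34
Reactants: 40 C14 senecioate
Product: 41 8,13-diol
Conditions: HF·pyridine, pyridine, THF, 0 to 25 °C
Reagents that add atoms: none
Why: Global desilylation under weakly acidic fluoride conditions frees O8 and O13 without triggering acyl migration or translactonisation.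

Step 35
Reactants: 41 8,13-diol
Product: 42 target CNP0279449.1
Conditions: Ac2O, pyridine, DMAP (cat.), CH2Cl2, 0 °C
Reagents that add atoms: acetic anhydride, CC(=O)OC(C)=O
Why: Acetylation of both hydroxyls completes the target without touching any stereocentre.

**Compound list**

1 | but-2-yn-1-ol | CC#CCO | starting material
2 | sodium cyclic (Z)-alkenylalanate of 1 (Al on C3, O–Al chelate, two 2-methoxyethoxy ligands) | CC1=CCO[Al-]1(OCCOC)OCCOC.[Na+] | intermediate (not isolated)
3 | (Z)-3-iodobut-2-en-1-ol | C/C(I)=C/CO | intermediate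
4 | (Z)-tert-butyl[(3-iodobut-2-en-1-yl)oxy]dimethylsilane | C/C(I)=C/CO[Si](C)(C)C(C)(C)C | intermediate
5 | (E)-3-(tributylstannyl)prop-2-en-1-ol | CCCC[Sn](CCCC)(CCCC)/C=C/CO | starting material
6 | (2E,4Z)-6-[(tert-butyldimethylsilyl)oxy]-4-methylhexa-2,4-dien-1-ol | OC/C=C/C(C)=C\CO[Si](C)(C)C(C)(C)C | intermediate
7 | [(2R,3R)-3-[(Z)-4-[(tert-butyldimethylsilyl)oxy]but-2-en-2-yl]oxiran-2-yl]methanol | OC[C@H]1O[C@@H]1/C(C)=C\CO[Si](C)(C)C(C)(C)C | intermediate
8 | (2S,3R)-3-[(Z)-4-[(tert-butyldimethylsilyl)oxy]but-2-en-2-yl]oxirane-2-carbaldehyde | O=C[C@H]1O[C@@H]1/C(C)=C\CO[Si](C)(C)C(C)(C)C | intermediate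
9 | ethyl (triphenylphosphoranylidene)acetate | CCOC(=O)C=P(c1ccccc1)(c1ccccc1)c1ccccc1 | starting material
10 | ethyl iodo(triphenylphosphoranylidene)acetate | CCOC(=O)C(I)=P(c1ccccc1)(c1ccccc1)c1ccccc1 | intermediate
11 | ethyl (Z)-2-iodo-3-[(2R,3R)-3-[(Z)-4-[(tert-butyldimethylsilyl)oxy]but-2-en-2-yl]oxiran-2-yl]prop-2-enoate | CCOC(=O)/C(I)=C/[C@H]1O[C@@H]1/C(C)=C\CO[Si](C)(C)C(C)(C)C | intermediate
12 | (Z)-2-iodo-3-[(2R,3R)-3-[(Z)-4-[(tert-butyldimethylsilyl)oxy]but-2-en-2-yl]oxiran-2-yl]prop-2-en-1-ol | OC/C(I)=C/[C@H]1O[C@@H]1/C(C)=C\CO[Si](C)(C)C(C)(C)C | intermediate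
13 | 4-methoxybenzyl ether of 12 at O14 (C6 still OTBS) | COc1ccc(COC/C(I)=C/[C@H]2O[C@@H]2/C(C)=C\CO[Si](C)(C)C(C)(C)C)cc1 | intermediate
14 | 13 with free C6 allylic alcohol (2,3-trans-epoxide, 4Z alkene, 1(10)Z vinyl iodide, 14-OPMB) | COc1ccc(COC/C(I)=C/[C@H]2O[C@@H]2/C(C)=C\CO)cc1 | intermediate
15 | bis-epoxy alcohol: 2,3-trans/4,5-cis diepoxide with C2–C5 as in the target (2R,3S,4S,5S), C6 = CH2OH, 1(10)Z vinyl iodide, 14-OPMB | COc1ccc(COC/C(I)=C/[C@H]2O[C@@H]2[C@@]2(C)O[C@H]2CO)cc1 | intermediate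
16 | fragment A: as 15 with C6 = CHO | COc1ccc(COC/C(I)=C/[C@H]2O[C@@H]2[C@@]2(C)O[C@H]2C=O)cc1 | intermediate
17 | 2,2-dimethyl-1,3-dioxan-5-one (fragment B) | CC1(C)OCC(=O)CO1 | starting material
18 | (6S,7S)-anti aldol: 4-substituted 2,2-dimethyl-1,3-dioxan-5-one whose C7 carries the C6 carbinol of fragment A; C6 configured as in the target | COc1ccc(COC/C(I)=C/[C@H]2O[C@@H]2[C@@]2(C)O[C@H]2[C@H](O)[C@@H]2OC(C)(C)OCC2=O)cc1 | intermediate
19 | 6-O-TES ether of 18 | COc1ccc(COC/C(I)=C/[C@H]2O[C@@H]2[C@@]2(C)O[C@H]2[C@H](O[Si](CC)(CC)CC)[C@@H]2OC(C)(C)OCC2=O)cc1 | intermediate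
20 | C8 alcohol: dioxan-5-ol with OH cis to the C7 side chain (6,8-anti; C8 as in the target), 6-OTES | COc1ccc(COC/C(I)=C/[C@H]2O[C@@H]2[C@@]2(C)O[C@H]2[C@H](O[Si](CC)(CC)CC)[C@@H]2OC(C)(C)OC[C@@H]2O)cc1 | intermediate
21 | 8-O-TBS ether of 20 | COc1ccc(COC/C(I)=C/[C@H]2O[C@@H]2[C@@]2(C)O[C@H]2[C@H](O[Si](CC)(CC)CC)[C@@H]2OC(C)(C)OC[C@@H]2O[Si](C)(C)C(C)(C)C)cc1 | intermediate
22 | C6 alcohol: 21 without the TES group | COc1ccc(COC/C(I)=C/[C@H]2O[C@@H]2[C@@]2(C)O[C@H]2[C@H](O)[C@@H]2OC(C)(C)OC[C@@H]2O[Si](C)(C)C(C)(C)C)cc1 | intermediate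
23 | benzyl 2-(diethoxyphosphoryl)acetate | CCOP(=O)(CC(=O)OCc1ccccc1)OCC | starting material
24 | benzyl 2-(diethoxyphosphoryl)-3-hydroxypropanoate (racemic) | CCOP(=O)(OCC)C(CO)C(=O)OCc1ccccc1 | intermediate
25 | benzyl 3-[(tert-butyldiphenylsilyl)oxy]-2-(diethoxyphosphoryl)propanoate (racemic) | CCOP(=O)(OCC)C(CO[Si](c1ccccc1)(c1ccccc1)C(C)(C)C)C(=O)OCc1ccccc1 | intermediate
26 | 3-[(tert-butyldiphenylsilyl)oxy]-2-(diethoxyphosphoryl)propanoic acid (racemic) | CCOP(=O)(OCC)C(CO[Si](c1ccccc1)(c1ccccc1)C(C)(C)C)C(O)=O | intermediate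
27 | 6-O-[3-(TBDPS-oxy)-2-(diethoxyphosphoryl)propanoyl] ester of 22 (C11 epimer mixture) | COc1ccc(COC/C(I)=C/[C@H]2O[C@@H]2[C@@]2(C)O[C@H]2[C@H](OC(=O)C(CO[Si](c3ccccc3)(c3ccccc3)C(C)(C)C)P(=O)(OCC)OCC)[C@@H]2OC(C)(C)OC[C@@H]2O[Si](C)(C)C(C)(C)C)cc1 | intermediate
28 | 7,9-diol: 27 without the acetonide (6-O-phosphonoacyl, 8-OTBS) | COc1ccc(COC/C(I)=C/[C@H]2O[C@@H]2[C@@]2(C)O[C@H]2[C@H](OC(=O)C(CO[Si](c3ccccc3)(c3ccccc3)C(C)(C)C)P(=O)(OCC)OCC)[C@H](O)[C@H](CO)O[Si](C)(C)C(C)(C)C)cc1 | intermediate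
29 | 9-O-TES ether of 28 (free C7 hydroxyl) | COc1ccc(COC/C(I)=C/[C@H]2O[C@@H]2[C@@]2(C)O[C@H]2[C@H](OC(=O)C(CO[Si](c3ccccc3)(c3ccccc3)C(C)(C)C)P(=O)(OCC)OCC)[C@H](O)[C@H](CO[Si](CC)(CC)CC)O[Si](C)(C)C(C)(C)C)cc1 | intermediate
30 | C7 ketone (α-acyloxy ketone; 8-OTBS, 9-OTES) | COc1ccc(COC/C(I)=C/[C@H]2O[C@@H]2[C@@]2(C)O[C@H]2[C@H](OC(=O)C(CO[Si](c3ccccc3)(c3ccccc3)C(C)(C)C)P(=O)(OCC)OCC)C(=O)[C@H](CO[Si](CC)(CC)CC)O[Si](C)(C)C(C)(C)C)cc1 | intermediate
31 | butenolide: 7(11)-en-6,12-olide with 13-OTBDPS, 8-OTBS, 9-OTES; C6 and C8 as in the target | COc1ccc(COC/C(I)=C/[C@H]2O[C@@H]2[C@@]2(C)O[C@H]2[C@@H]2OC(=O)C(CO[Si](c3ccccc3)(c3ccccc3)C(C)(C)C)=C2[C@H](CO[Si](CC)(CC)CC)O[Si](C)(C)C(C)(C)C)cc1 | intermediate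
32 | C9 primary alcohol of 31 | COc1ccc(COC/C(I)=C/[C@H]2O[C@@H]2[C@@]2(C)O[C@H]2[C@@H]2OC(=O)C(CO[Si](c3ccccc3)(c3ccccc3)C(C)(C)C)=C2[C@H](CO)O[Si](C)(C)C(C)(C)C)cc1 | intermediate
33 | iodo-aldehyde: C9 = CHO | COc1ccc(COC/C(I)=C/[C@H]2O[C@@H]2[C@@]2(C)O[C@H]2[C@@H]2OC(=O)C(CO[Si](c3ccccc3)(c3ccccc3)C(C)(C)C)=C2[C@H](C=O)O[Si](C)(C)C(C)(C)C)cc1 | intermediate
34 | macrocycle: 1(10)Z-2,3:4,5-diepoxygermacra-1(10),7(11)-dien-6,12-olide with 9-OH, 8-OTBS, 13-OTBDPS, 14-OPMB; all ring stereocentres as in the target | CC(C)(C)[Si](c1ccccc1)(c1ccccc1)OCC1=C2[C@@H](O[Si](C)(C)C(C)(C)C)[C@H](O)/C(COCc3ccc(OC)cc3)=C\[C@H]3O[C@@H]3[C@@]3(C)O[C@H]3[C@@H]2OC1=O | intermediate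
35 | 2-methylprop-2-en-1-ol | CC(=C)CO | starting material
36 | (R)-(2-methyloxiran-2-yl)methanol | OC[C@]1(C)CO1 | intermediate
37 | (S)-2-methyloxirane-2-carboxylic acid | OC(=O)[C@]1(C)CO1 | intermediate
38 | 9-O-[(S)-2-methyloxirane-2-carbonyl] ester of 34 | CC(C)(C)[Si](c1ccccc1)(c1ccccc1)OCC1=C2[C@@H](O[Si](C)(C)C(C)(C)C)[C@H](OC(=O)[C@]3(C)CO3)/C(COCc3ccc(OC)cc3)=C\[C@H]3O[C@@H]3[C@@]3(C)O[C@H]3[C@@H]2OC1=O | intermediate
39 | C14 alcohol: 38 without PMB | CC(C)(C)[Si](c1ccccc1)(c1ccccc1)OCC1=C2[C@@H](O[Si](C)(C)C(C)(C)C)[C@H](OC(=O)[C@]3(C)CO3)/C(CO)=C\[C@H]3O[C@@H]3[C@@]3(C)O[C@H]3[C@@H]2OC1=O | intermediate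
40 | 14-O-(3-methylbut-2-enoyl) ester of 39 | CC(C)(C)[Si](c1ccccc1)(c1ccccc1)OCC1=C2[C@@H](O[Si](C)(C)C(C)(C)C)[C@H](OC(=O)[C@]3(C)CO3)/C(COC(=O)C=C(C)C)=C\[C@H]3O[C@@H]3[C@@]3(C)O[C@H]3[C@@H]2OC1=O | intermediate
41 | 8,13-diol: 40 without both silyl groups | OCC1=C2[C@@H](O)[C@H](OC(=O)[C@]3(C)CO3)/C(COC(=O)C=C(C)C)=C\[C@H]3O[C@@H]3[C@@]3(C)O[C@H]3[C@@H]2OC1=O | intermediate
42 | CNP0279449.1: (1(10)Z,2R,3S,4S,5S,6R,8R,9R)-8,13-diacetoxy-2,3:4,5-diepoxy-9-[(S)-2-methyloxirane-2-carbonyloxy]-14-(3-methylbut-2-enoyloxy)germacra-1(10),7(11)-dien-6,12-olide | CC(=O)OCC1=C2[C@@H](OC(C)=O)[C@H](OC(=O)[C@]3(C)CO3)/C(COC(=O)C=C(C)C)=C\[C@H]3O[C@@H]3[C@@]3(C)O[C@H]3[C@@H]2OC1=O | target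

**Totals**
Total step count: 35. Longest linear sequence: 29 steps (1–5, 7–17, 21–28, 31–35, from but-2-yn-1-ol).

**Three steps most likely to fail**

Step 13 (key aldol). The required C6 configuration is the anti-Felkin one for the cis-epoxy aldehyde, so catalyst and substrate control are opposed. The fallback sets out from 16 and 17 and comes back at 27. If the aldehyde's own facial bias wins, the adduct isolated is the C6 epimer, the (6R,7S)-aldol F1. It is carried through the same four operations: Et3SiOTf gives the 6-epi TES ether F2, LiBH(s-Bu)3 gives the 6-epi C8 alcohol F3 under the same ring control, t-BuMe2SiOTf gives the 6-epi bis-silyl ether F4, and HF·pyridine releases the 6-epi C6 alcohol F5. Mitsunobu esterification of F5 with acid 26 (PPh3, DIAD, toluene, 0 to 25 °C) then installs the phosphonoacetate with inversion at C6 and gives 27, so stereocontrol at C6 moves from the C–C bond formation to an SN2 step.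

Step 22 (acetonide removal next to two epoxides and free hydroxyls). The fallback sets out from 27 and comes back at 29, bypassing 28. It replaces protic methanolysis by a non-protic silyl-triflate ring opening: Et3SiOTf and i-Pr2NEt in CH2Cl2 (−78 to 0 °C) silylate the less hindered acetal oxygen and eliminate, giving the 9-O-triethylsilyl 7-O-(prop-1-en-2-yl) ether F6. The very labile enol ether is then hydrolysed on oxalic-acid-doped silica in wet CH2Cl2 at 0 °C to give 29 directly.

Step 28 (macrocyclisation; C9 configuration not secure).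

**Further compounds**
F1 | step 13 | (6R,7S)-aldol, C6 epimer of 18 | COc1ccc(COC/C(I)=C/[C@H]2O[C@@H]2[C@@]2(C)O[C@H]2[C@@H](O)[C@@H]2OC(C)(C)OCC2=O)cc1
F2 | step 13 | 6-epi TES ether, C6 epimer of 19 | COc1ccc(COC/C(I)=C/[C@H]2O[C@@H]2[C@@]2(C)O[C@H]2[C@@H](O[Si](CC)(CC)CC)[C@@H]2OC(C)(C)OCC2=O)cc1
F3 | step 13 | 6-epi C8 alcohol, C6 epimer of 20 | COc1ccc(COC/C(I)=C/[C@H]2O[C@@H]2[C@@]2(C)O[C@H]2[C@@H](O[Si](CC)(CC)CC)[C@@H]2OC(C)(C)OC[C@@H]2O)cc1
F4 | step 13 | 6-epi bis-silyl ether, C6 epimer of 21 | COc1ccc(COC/C(I)=C/[C@H]2O[C@@H]2[C@@]2(C)O[C@H]2[C@@H](O[Si](CC)(CC)CC)[C@@H]2OC(C)(C)OC[C@@H]2O[Si](C)(C)C(C)(C)C)cc1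
F5 | step 13 | 6-epi C6 alcohol, C6 epimer of 22 | COc1ccc(COC/C(I)=C/[C@H]2O[C@@H]2[C@@]2(C)O[C@H]2[C@@H](O)[C@@H]2OC(C)(C)OC[C@@H]2O[Si](C)(C)C(C)(C)C)cc1
F6 | step 22 | 9-O-triethylsilyl 7-O-(prop-1-en-2-yl) ether from 27 | COc1ccc(COC/C(I)=C/[C@H]2O[C@@H]2[C@@]2(C)O[C@H]2[C@H](OC(=O)C(CO[Si](c3ccccc3)(c3ccccc3)C(C)(C)C)P(=O)(OCC)OCC)[C@H](OC(C)=C)[C@H](CO[Si](CC)(CC)CC)O[Si](C)(C)C(C)(C)C)cc1
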